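The plan rests on cutting C10–C11 of the oxocane (chain numbering, C1 = alkyne CH). The ring holds a 1,3-dioxygen pattern, acetate O–C10–C11–C12–ring O, an aldol retron in which C12 is a latent oxocarbenium carbon. The precursor is acyclic: O6 carries a 1,1-disubstituted enol ether (C11=C12, C13–C15 attached) and C10 is a dibenzyl acetal next to the C9 and C7 chlorides. One Lewis-acid operation joins C11 to C10, closes the eight-membered ring, and lets the O10 benzyl group hand a hydride to C12. This sets C10 and the 6,12-trans ether and frees the C10 hydroxyl.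

Key step: step 9

Remark: atoms are numbered along the C15 chain of the target. C1 is the alkyne CH, C6 and C12 are the ring carbons on the ring oxygen O6, C15 is the methyl, and O10 is the oxygen on C10. Ipc = isopinocampheyl, TBS = tert-butyldimethylsilyl, Bn = benzyl.

Step 1
Reactants: 1 (R)-2-hydroxybutanoic acid
Product: 3 (R)-2-[(tert-butyldimethylsilyl)oxy]butanoic acid, via bis-silyl derivative 2 (not isolated)
Conditions: TBSCl (2.2 equiv), imidazole, DMF, rt; then THF–H2O–AcOH, rt
Reagents that add atoms: tert-butyldimethylsilyl chloride, CC(C)(C)[Si](C)(C)Cl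
Why: Silylation of both OH groups followed by selective hydrolysis of the far more labile silyl ester should leave the silyl ether acid, and C13 (R) comes unchanged from the chiral pool.

Step 2
Reactants: 4 3-bromo-1-(trimethylsilyl)prop-1-yne; 5 triethyl phosphite
Product: 6 diethyl [3-(trimethylsilyl)prop-2-yn-1-yl]phosphonate
Conditions: neat, 120 °C
Reagents that add atoms: none
Why: Michaelis–Arbuzov reaction of a primary propargylic bromide, with no stereocentre involved.

Step 3
Reactants: 7 allyl chloride; 8 3-(benzyloxy)propanal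
Product: 10 (3S,4S)-6-(benzyloxy)-3-chlorohex-1-en-4-ol (C6 OH, C7 Cl, syn), via chloroallylborane 9 (not isolated)
Conditions: 7, (+)-Ipc2BOMe, LiN(c-Hex)2, Et2O, −95 °C; BF3·OEt2; 8, −95 °C; then 30% H2O2, aq NaHCO3, 0 °C
Reagents that add atoms: none
Why: In this asymmetric allylboration (Brown type) with a (Z)-γ-chloroallylborane, the closed chair transition state turns the Z geometry into the 6,7-syn chlorohydrin and the Ipc groups derived from (−)-α-pinene should select the aldehyde face that gives 6S,7S.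

Step 4
Reactants: 10 chlorohydrin; 3 silyloxy acid
Product: 11 (3S,4S)-6-(benzyloxy)-3-chlorohex-1-en-4-yl (2R)-2-[(tert-butyldimethylsilyl)oxy]butanoate
Conditions: DCC, DMAP (cat.), CH2Cl2, 0 °C → rt
Reagents that add atoms: none
Why: Steglich esterification attaches C12–C15 to O6 with retention at C6 and C13, and the conditions are too mild to close the chlorohydrin to an epoxide.

Step 5
Reactants: 11 ester
Product: 12 (3S,4S)-1-(benzyloxy)-4-chloro-7-oxoheptan-3-yl (2R)-2-[(tert-butyldimethylsilyl)oxy]butanoate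
Conditions: Rh(acac)(CO)2 (2 mol %), BIPHEPHOS (4 mol %), CO/H2 (1:1, 10 bar), toluene, 50 °C
Reagents that add atoms: carbon monoxide, [C-]#[O+]
Why: In this linear-selective hydroformylation the bulky bisphosphite should keep rhodium on the terminal carbon, away from the position β to chloride, so that C10 is added as the aldehyde without touching the stereocentres.

Step 6
Reactants: 12 aldehyde
Product: 13 (3S,4S,6S)-1-(benzyloxy)-4,6-dichloro-7-oxoheptan-3-yl (2R)-2-[(tert-butyldimethylsilyl)oxy]butanoate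
Conditions: (5S)-5-benzyl-2,2,3-trimethylimidazolidin-4-one·TFA (10 mol %), 2,3,4,5,6,6-hexachlorocyclohexa-2,4-dien-1-one, acetone, −30 °C; used crude
Reagents that add atoms: 2,3,4,5,6,6-hexachlorocyclohexa-2,4-dien-1-one, O=C1C(Cl)=C(Cl)C(Cl)=C(Cl)C1(Cl)Cl
Why: In this enamine-catalysed asymmetric α-chlorination the benzyl group of the catalyst shields one face of the E-enamine, so C9 is set by the catalyst (the 5S catalyst is the one expected to give 9S) and not by the remote C7.

Step 7
Reactants: 13 α-chloro aldehyde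
Product: 14 (3S,4S,6S)-1,7,7-tris(benzyloxy)-4,6-dichloroheptan-3-yl (2R)-2-[(tert-butyldimethylsilyl)oxy]butanoate
Conditions: BnOTMS (2.5 equiv), TMSOTf (10 mol %), CH2Cl2, −78 → −30 °C
Reagents that add atoms: benzyloxytrimethylsilane, C[Si](C)(C)OCc1ccccc1
Why: Silyl-triflate-catalysed acetalisation with an alkoxysilane (Noyori conditions) is cold and non-basic, so the labile α-chloro stereocentre C9 should not epimerise.

Step 8
Reactants: 14 acetal ester
Product: 15 (3R)-3-[(tert-butyldimethylsilyl)oxy]-2-{[(3S,4S,6S)-1,7,7-tris(benzyloxy)-4,6-dichloroheptan-3-yl]oxy}pent-1-ene (enol ether, C11=C12)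
Conditions: Cp2TiMe2 (3 equiv), toluene, 75 °C, dark
Reagents that add atoms: dimethyltitanocene Cp2TiMe2, [CH3-].[CH3-].[Ti+4].[cH-]1cccc1.[cH-]1cccc1
Why: Petasis methylenation turns the ester carbonyl C12 into the 1,1-disubstituted enol ether (new CH2 = C11) under neutral conditions that should spare the acetal, the chlorides, the silyl and benzyl ethers and C13.

Step 9
Reactants: 15 enol ether acetal
Product: 18 (2R,4S,5S,7S,8S)-8-[2-(benzyloxy)ethyl]-2-{(1R)-1-[(tert-butyldimethylsilyl)oxy]propyl}-5,7-dichlorooxocan-4-ol, via ring-closed oxocarbenium triflate 16 (not isolated), via mixed benzaldehyde acetal 17 (not isolated)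
Conditions: TMSOTf (0.3 equiv), 2,6-di-tert-butyl-4-methylpyridine (0.5 equiv), CH2Cl2 (0.002 M), −78 → −20 °C; then THF–H2O–AcOH, 0 °C
Reagents that add atoms: none
Why: Proposed new method: TMSOTf ionises the dibenzyl acetal to the O-benzyl oxocarbenium ion at C10, the enol ether attacks it through C11 to give the ring-closed C12 oxocarbenium ion 16, the OCH2Ph group on O10 then passes a hydride to C12 by a 1,5-shift through a six-membered chair, BnOTMS caps the resulting benzaldehyde-derived cation as 17 and returns TMSOTf, and mild acid releases 18. The closest known reaction types are the Lewis-acid addition of alkyl enol ethers to acetals and aldehydes (Mukaiyama-type aldol, as used in aldol–Prins cascades), Prins closures of oxocenes, and intramolecular hydride delivery of the Evans–Tishchenko and 1,5-hydride-transfer kind; their union in one medium-ring closure is what is new. The oxocane closes in the 8-(enolendo)-exo-trig mode, and no other ring survives the step. C10 is set by C9: the C9–Cl bond stands antiperiplanar to the incoming C11 (polar Felkin–Anh) while the oxocarbenium oxygen with its benzyl group turns outward, anti to C8, so chlorine and oxygen end pseudo-equatorial and 9,10-trans (10S). C12 is set by C10: the tethered hydride can reach only the face of C12 that is syn to O10, which gives 12R and the 6,12-trans ether that an external hydride would not be expected to favour, and the transfer should be downhill because a dialkyl oxocarbenium ion flanked by two C–O bonds is traded for an aryl-stabilised one. The step needs cyclisation to beat oligomerisation and proton loss, which high dilution, the hindered pyridine and the fact that the enol ether is the only strong π-nucleophile and the O10 benzyl the only hydride source within 1,5-reach should secure.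

Step 10
Reactants: 18 oxocanol
Product: 19 (2R,4S,5S,7S,8S)-8-[2-(benzyloxy)ethyl]-2-{(1R)-1-[(tert-butyldimethylsilyl)oxy]propyl}-5,7-dichlorooxocan-4-yl acetate
Conditions: Ac2O, pyridine, DMAP (cat.), CH2Cl2, 0 °C → rt
Reagents that add atoms: acetic anhydride, CC(=O)OC(C)=O
Why: Acylation of the only free hydroxyl proceeds with retention at C10, and the weak base should not turn the trans chlorohydrin into an epoxide.

Step 11
Reactants: 19 acetate
Product: 20 (2R,4S,5S,7S,8S)-2-{(1R)-1-[(tert-butyldimethylsilyl)oxy]propyl}-5,7-dichloro-8-(2-hydroxyethyl)oxocan-4-yl acetate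
Conditions: H2 (1 atm), Pd/C, EtOAc, rt
Reagents that add atoms: none
Why: Hydrogenolysis removes the one remaining benzyl ether, and unactivated secondary chlorides, the acetate and the silyl ether are not expected to react under neutral conditions.

Step 12
Reactants: 20 primary alcohol
Product: 21 (2R,4S,5S,7S,8S)-2-{(1R)-1-[(tert-butyldimethylsilyl)oxy]propyl}-5,7-dichloro-8-(2-oxoethyl)oxocan-4-yl acetate
Conditions: Dess–Martin periodinane, CH2Cl2, 0 °C → rt
Reagents that add atoms: none
Why: Dess–Martin oxidation gives the β-alkoxy aldehyde (C4) under near-neutral conditions that should avoid β-elimination of O6.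

Step 13
Reactants: 21 aldehyde; 6 phosphonate
Product: 22 (2R,4S,5S,7S,8S)-2-{(1R)-1-[(tert-butyldimethylsilyl)oxy]propyl}-5,7-dichloro-8-[(2E)-5-(trimethylsilyl)pent-2-en-4-yn-1-yl]oxocan-4-yl acetate
Conditions: 6, LiN(SiMe3)2, THF, −78 °C; then 21, −78 → 0 °C
Reagents that add atoms: none
Why: The Horner–Wadsworth–Emmons reaction of the alkynyl-stabilised phosphonate anion should give the E C3=C4 alkene, and the low temperature protects the acetate, the chlorides and the β-alkoxy aldehyde.

Step 14
Reactants: 22 silyl enyne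
Product: 23 (2R,4S,5S,7S,8S)-5,7-dichloro-2-[(1R)-1-hydroxypropyl]-8-[(2E)-pent-2-en-4-yn-1-yl]oxocan-4-yl acetate
Conditions: Bu4NF, AcOH (1:1), THF, 0 °C → rt
Reagents that add atoms: none
Why: Buffered fluoride desilylation cleaves the O–TBS and the alkynyl C–SiMe3 bonds in one operation, and the acetic acid keeps the medium from attacking the acetate or the halides.

Step 15
Reactants: 23 secondary alcohol
Product: 24 (2R,4S,5S,7S,8S)-2-[(1S)-1-bromopropyl]-5,7-dichloro-8-[(2E)-pent-2-en-4-yn-1-yl]oxocan-4-yl acetate (target)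
Conditions: CBr4, P(n-Oct)3, toluene, 70 °C
Reagents that add atoms: carbon tetrabromide, BrC(Br)(Br)Br
Why: Appel-type bromination displaces the alkoxyphosphonium group by bromide in an SN2 step, so 13R inverts to 13S.

Compound list
1 | (R)-2-hydroxybutanoic acid | OC(=O)[C@H](O)CC | starting material
2 | tert-butyldimethylsilyl (R)-2-[(tert-butyldimethylsilyl)oxy]butanoate | CC(C)(C)[Si](C)(C)OC(=O)[C@H](O[Si](C)(C)C(C)(C)C)CC | intermediate
3 | (R)-2-[(tert-butyldimethylsilyl)oxy]butanoic acid | OC(=O)[C@H](O[Si](C)(C)C(C)(C)C)CC | intermediate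
4 | 3-bromo-1-(trimethylsilyl)prop-1-yne | C[Si](C)(C)C#CCBr | starting material
5 | triethyl phosphite | CCOP(OCC)OCC | starting material
6 | diethyl [3-(trimethylsilyl)prop-2-yn-1-yl]phosphonate | CCOP(=O)(CC#C[Si](C)(C)C)OCC | intermediate
7 | allyl chloride | C=CCCl | starting material
8 | 3-(benzyloxy)propanal | O=CCCOCc1ccccc1 | starting material
9 | (Z)-(3-chloroallyl)diisopinocampheylborane, Ipc from (−)-α-pinene | Cl/C=C\CB([C@H]1C[C@H]2C[C@@H]([C@@H]1C)C2(C)C)[C@H]1C[C@H]2C[C@@H]([C@@H]1C)C2(C)C | intermediate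
10 | (3S,4S)-6-(benzyloxy)-3-chlorohex-1-en-4-ol | c1ccccc1COCC[C@H](O)[C@H](C=C)Cl | intermediate
11 | (3S,4S)-6-(benzyloxy)-3-chlorohex-1-en-4-yl (2R)-2-[(tert-butyldimethylsilyl)oxy]butanoate | c1ccccc1COCC[C@H](OC(=O)[C@H](O[Si](C)(C)C(C)(C)C)CC)[C@H](C=C)Cl | intermediate
12 | (3S,4S)-1-(benzyloxy)-4-chloro-7-oxoheptan-3-yl (2R)-2-[(tert-butyldimethylsilyl)oxy]butanoate | c1ccccc1COCC[C@H](OC(=O)[C@H](O[Si](C)(C)C(C)(C)C)CC)[C@H](CCC=O)Cl | intermediate
13 | (3S,4S,6S)-1-(benzyloxy)-4,6-dichloro-7-oxoheptan-3-yl (2R)-2-[(tert-butyldimethylsilyl)oxy]butanoate | c1ccccc1COCC[C@H](OC(=O)[C@H](O[Si](C)(C)C(C)(C)C)CC)[C@H](C[C@@H](C=O)Cl)Cl | intermediate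
14 | (3S,4S,6S)-1,7,7-tris(benzyloxy)-4,6-dichloroheptan-3-yl (2R)-2-[(tert-butyldimethylsilyl)oxy]butanoate | c1ccccc1COCC[C@H](OC(=O)[C@H](O[Si](C)(C)C(C)(C)C)CC)[C@H](C[C@@H](C(OCc1ccccc1)OCc1ccccc1)Cl)Cl | intermediate
15 | (3R)-3-[(tert-butyldimethylsilyl)oxy]-2-{[(3S,4S,6S)-1,7,7-tris(benzyloxy)-4,6-dichloroheptan-3-yl]oxy}pent-1-ene | c1ccccc1COCC[C@H](OC(=C)[C@H](O[Si](C)(C)C(C)(C)C)CC)[C@H](C[C@@H](C(OCc1ccccc1)OCc1ccccc1)Cl)Cl | intermediate
16 | ring-closed oxocarbenium triflate (C12=O6 cation, 10-O-benzyl) | c1ccccc1COCC[C@@H]2[O+]=C([C@H](O[Si](C)(C)C(C)(C)C)CC)C[C@H](OCc1ccccc1)[C@@H](Cl)C[C@@H]2Cl.[O-]S(=O)(=O)C(F)(F)F | intermediate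
17 | 10-O-[benzyloxy(phenyl)methyl] mixed acetal of 18 | c1ccccc1COCC[C@@H]2O[C@@H]([C@H](O[Si](C)(C)C(C)(C)C)CC)C[C@H](OC(OCc1ccccc1)c1ccccc1)[C@@H](Cl)C[C@@H]2Cl | intermediate
18 | (2R,4S,5S,7S,8S)-8-[2-(benzyloxy)ethyl]-2-{(1R)-1-[(tert-butyldimethylsilyl)oxy]propyl}-5,7-dichlorooxocan-4-ol | c1ccccc1COCC[C@@H]2O[C@@H]([C@H](O[Si](C)(C)C(C)(C)C)CC)C[C@H](O)[C@@H](Cl)C[C@@H]2Cl | intermediate
19 | (2R,4S,5S,7S,8S)-8-[2-(benzyloxy)ethyl]-2-{(1R)-1-[(tert-butyldimethylsilyl)oxy]propyl}-5,7-dichlorooxocan-4-yl acetate | c1ccccc1COCC[C@@H]2O[C@@H]([C@H](O[Si](C)(C)C(C)(C)C)CC)C[C@H](OC(C)=O)[C@@H](Cl)C[C@@H]2Cl | intermediate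
20 | (2R,4S,5S,7S,8S)-2-{(1R)-1-[(tert-butyldimethylsilyl)oxy]propyl}-5,7-dichloro-8-(2-hydroxyethyl)oxocan-4-yl acetate | OCC[C@@H]1O[C@@H]([C@H](O[Si](C)(C)C(C)(C)C)CC)C[C@H](OC(C)=O)[C@@H](Cl)C[C@@H]1Cl | intermediate
21 | (2R,4S,5S,7S,8S)-2-{(1R)-1-[(tert-butyldimethylsilyl)oxy]propyl}-5,7-dichloro-8-(2-oxoethyl)oxocan-4-yl acetate | O=CC[C@@H]1O[C@@H]([C@H](O[Si](C)(C)C(C)(C)C)CC)C[C@H](OC(C)=O)[C@@H](Cl)C[C@@H]1Cl | intermediate
22 | (2R,4S,5S,7S,8S)-2-{(1R)-1-[(tert-butyldimethylsilyl)oxy]propyl}-5,7-dichloro-8-[(2E)-5-(trimethylsilyl)pent-2-en-4-yn-1-yl]oxocan-4-yl acetate | C[Si](C)(C)C#C/C=C/C[C@@H]1O[C@@H]([C@H](O[Si](C)(C)C(C)(C)C)CC)C[C@H](OC(C)=O)[C@@H](Cl)C[C@@H]1Cl | intermediate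
23 | (2R,4S,5S,7S,8S)-5,7-dichloro-2-[(1R)-1-hydroxypropyl]-8-[(2E)-pent-2-en-4-yn-1-yl]oxocan-4-yl acetate | C#C/C=C/C[C@@H]1O[C@@H]([C@H](O)CC)C[C@H](OC(C)=O)[C@@H](Cl)C[C@@H]1Cl | intermediate
24 | (2R,4S,5S,7S,8S)-2-[(1S)-1-bromopropyl]-5,7-dichloro-8-[(2E)-pent-2-en-4-yn-1-yl]oxocan-4-yl acetate | C#C/C=C/C[C@@H]1O[C@@H]([C@@H](Br)CC)C[C@H](OC(C)=O)[C@@H](Cl)C[C@@H]1Cl | target

Total step count: 15. Longest linear sequence: 13 steps (steps 3 to 15, from 8).

Steps most likely to fail

Step 9. Four things may go wrong: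
- The hydride transfer may lag behind proton loss from the ring-closed cation.
- The cation may be captured by benzyloxide before the hydride arrives.
- The closure may lose to oligomerisation.
- The facial selectivity at C10 may be poor.

Step 5. The allylic chloride may be lost through a branched rhodium alkyl (β-chloride elimination), or the alkene may migrate before carbonylation. The fallback sets out from 11. Cross metathesis with crotonaldehyde (second-generation Hoveyda–Grubbs catalyst, CH2Cl2, 40 °C) should give enal F1. Iminium-catalysed transfer hydrogenation with a Hantzsch ester (dibenzylammonium trifluoroacetate, THF) then reduces C8=C9 and comes back at 12.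

Step 15. The ring oxygen O6 may take part in the departure of the activated C13 oxygen, which would erode the inversion or contract the ring. Elimination towards C14 may also compete at 70 °C. The fallback sets out from 23. Chloromethanesulfonyl chloride and 2,6-lutidine (CH2Cl2, 0 °C) give the isolable chloromethanesulfonate F2. Displacement with LiBr (DMF, rt) by a plain SN2 reaction comes back at 24.

Further compounds
F1 | step 5 | (3S,4S,5E)-1-(benzyloxy)-4-chloro-7-oxohept-5-en-3-yl (2R)-2-[(tert-butyldimethylsilyl)oxy]butanoate | c1ccccc1COCC[C@H](OC(=O)[C@H](O[Si](C)(C)C(C)(C)C)CC)[C@H](/C=C/C=O)Cl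
F2 | step 15 | 13-O-chloromethanesulfonate of 23 | C#C/C=C/C[C@@H]1O[C@@H]([C@H](OS(=O)(=O)CCl)CC)C[C@H](OC(C)=O)[C@@H](Cl)C[C@@H]1Cl
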